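## The problem

The target is a C20 furanoditerpenoid acetate in which three carbocycles meet at one central CH: ring B is a cyclohexene carrying a fused α,β-unsaturated γ-lactone, ring A is a cyclohexane with an exocyclic methylene next to an acetoxy carbon, and ring C is a cycloheptanone fused to the 2,3-bond of a furan. All three ring fusions are cis, so rings A and C lie on one face of ring B, while the lactone CH2, the C-methyl group and the angular hydrogens lie on the other. Five stereocentres must be set: the lactone quaternary carbon (S), the central CH (S), the methyl-bearing quaternary carbon (R), the furyl-bearing CH (R) and the acetoxy carbon (S). Two are quaternary and three are contiguous, and the bond from the methyl-bearing quaternary carbon to the central CH, flanked by the lactone quaternary carbon, is the hardest to make by polar chemistry. The lactone quaternary carbon is the one centre that can be made alone from a flat precursor; its two arms can then decide the face on which rings C and A are built, and once tied into the lactone it fixes the shape of ring B for the last two centres. The furan (acid, ozone, peracids), the exocyclic alkene with its allylic acetate (acid), the butenolide (strong base, hydride) and the furfuryl CH (epimerisable through the acylfuran) rule out rough treatment late in the route. The enabling feature is in ring C: the ketone carbon and the furyl-bearing ring B carbon sit on neighbouring furan carbons, so a bond from the ketone α-carbon to the furyl-bearing carbon would close a five-membered ring, and the two remaining ring C atoms (central CH, methyl-bearing carbon) would complete a cyclobutane. Ring C is therefore the two-carbon ring expansion product of an enone–alkene [2+2] adduct between a furyl enone and the ring B alkene, and the hindered bond can be made by collapse of a diradical.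

## Retrosynthesis

**Acetate and ring A (32 ⇒ 31 ⇒ 29).** After removal of the acetyl group, the ring A bond between the carbinol carbon and the methylene-bearing carbon of 31 is cut. This leads to aldehyde 29, which carries a terminal alkyne on the methyl-bearing quaternary carbon. A reductive alkyne–aldehyde cyclisation makes this bond, the exocyclic methylene and the allylic oxygen in one operation; an aldol or a vinyl-halide addition would need extra steps to reach the same oxidation pattern. The forward reaction must close a six-membered ring and set the carbinol configuration, for which the lactone-locked ring B is relied on.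

**Aldehyde from an allyl group (29 ⇒ 28).** The aldehyde carbon is traced back to the internal carbon of an allyl group in 28. An allyl group survives every earlier step and is put in when the quaternary carbon is made. The forward step must cleave a monosubstituted alkene in the presence of a furan, an alkyne and a butenolide.

**Ring C by two-carbon ring expansion (28 ⇒ 27).** In the reverse sense the ketone α-CH2 of 28 is joined to the furyl-bearing CH, which turns the cycloheptanone into cyclobutane 27. Forward, this is a reductive cleavage of the cyclobutane bond next to the ketone. The alternative, closing the seven-membered ring directly at the quaternary carbon, would have to form the most hindered bond of the molecule by polar means. The forward step must cleave the ring-fusion bond and not the other cyclobutane bond at the α-carbon, and must deliver hydrogen to the furyl carbon on the convex face.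

**Lactone opened (27 ⇒ 25).** The butenolide of 27 is opened to methyl ester and tert-butyldiphenylsilyl ether 25. The open form is needed one step earlier, where a bulky silyloxymethyl arm must block one face of ring B; the closed lactone would leave the allyl arm as the larger group and reverse the face. Closing the lactone before the fragmentation locks ring B for the protonation of step 15.

**The key cut (25 ⇒ 24).** Two cyclobutane bonds of 25 are cut: α-carbon to furyl-bearing carbon, and β-carbon to the neighbouring ring B CH. This gives 24, a cyclohexa-1,4-diene with a single stereocentre and an enynone arm on the furan. Four stereocentres and two rings fall away. The forward step is an intramolecular enone–alkene photocycloaddition that must choose the allyl face of ring B and place the ethynyl group beside the quaternary carbon.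

**The enynone arm (24 ⇒ 23 ⇒ 18 + 20; 20 ⇒ 19).** The bond between furan C3 and the carbonyl carbon is cut at the alcohol oxidation level. This gives furyl bromide 18 and enynal 20, one oxidation away from commercial enynol 19. Acylation at the ketone level would expose an ynenone to an organometallic; the enal adds cleanly at carbon. The forward step needs a furyl–metal species that tolerates the ester of 18.

**The carboxyl carbon (18 ⇒ 17 ⇒ 15 ⇒ 14).** The ester carbon is cut off as carbon monoxide, leading to enol triflate 17, to ketone 15 and to hydroxy ketone 14. The ketone has only one enolisable side, so the triflate can form in one way only.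

**Furan onto ring B, and the one-carbon arm (14 ⇒ 12 ⇒ 8 + 9).** The hydroxymethyl group of 14 is the reduced amide carbonyl of 12, and its ketone is the hydrolysed methyl enol ether. The furan–ring B bond of 12 is cut to enol triflate 8 and 3-bromofuran 9. A coupling at this bond is chosen over addition of a furyl–metal to a ketone followed by dehydration, because dehydration would move the double bond toward the CH2 group.

**Quaternary carbon and the position of the double bond (8 ⇒ 7 ⇒ 4 ⇒ 3 ⇒ 1 + 2 + 5).** Triflate 8 comes from silyl enol ether 7, and 7 from Birch reduction–allylation of benzamide 4, made from acid 1, amine 2 and allyl bromide 5 through phenol 3. The aromatic ring supplies ring B, the carboxyl carbon becomes the lactone CH2, and the two ring oxygens mark the carbons that will carry the carboxyl group and the furan. The oxygen para to the methoxy group is carried as a silyl ether rather than a methyl ether: a methyl enol ether could only be used through its ketone, which would enolise toward the doubly activated CH2, whereas a silyl enol ether is converted to the triflate with the double bond where the Birch step left it. The forward step must set the quaternary carbon under control of the amide auxiliary.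

## Roads not taken

**Alternative 1:** The cut is the ring A bond between the CH2 group and the lactone quaternary carbon, formed together with a ring A ketone. Forward, the potassium alkoxide of bridged vinyl carbinol A1 (KH, 18-crown-6) would undergo an anionic oxy-Cope rearrangement: the bond from the carbinol carbon to the bridgehead breaks and the vinyl terminus bonds to the butenolide β-carbon, giving ring A ketone A2 on work-up.
- Merits: the step is thermal and stereospecific, and the bicyclo[2.2.2]octene of A1 can place the vinyl group over the alkene bridge on one side only, so the quaternary carbon forms with a fixed configuration. Rings A and B appear together and ring C is already present. There is no photochemistry and no cyclobutane to cleave, so in certainty of the bond-forming event this road is at least as good as the chosen one.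
- Weak points: A1 is itself a hard target (a bridged core carrying the furan-fused seven-membered ring, a tetrasubstituted butenolide alkene and a tertiary vinyl carbinol). The alkoxide conditions threaten the butenolide through deprotonation at its OCH2 group. A2 lacks the exocyclic methylene and the oxygen of the acetate, so methylenation of a ketone beside a quaternary carbon, an allylic oxidation of uncertain face selectivity and a ketal removal must follow.
- Comparison: the chosen plan reaches its key-step substrate 24 from an aromatic acid with one stereocentre and closes ring A with the final oxidation pattern in one step.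

**Alternative 2:** The cut is the ring C bond between the ketone α-CH2 and the methyl-bearing quaternary carbon. Forward, nine-membered cyclic allyl vinyl ether A3 would undergo a Claisen rearrangement on heating: the enol CH2 bonds to the methyl-bearing alkene carbon, the ring contracts from nine to seven, and tetracyclic ketone A4 forms with the exocyclic methylene.
- Merits: one thermal step makes the quaternary carbon, the ketone and the methylene, and the acetate oxygen is already in place as an ether. The end game (deprotection, oxidation of the diol to the butenolide, acetylation) is shorter and free of the face and regiochemistry questions of steps 13 and 15. In this respect the road is better than the chosen one.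
- Weak points: the new bond goes to a tetrasubstituted alkene carbon beside the central CH, the same congestion, now to be overcome thermally inside a medium ring whose boat or chair preference decides the configuration. A3 needs rings A and B with four stereocentres, including the lactone quaternary carbon, before a nine-membered ring is closed and a hindered furoate carbonyl is methylenated (Cp2TiCH2·AlClMe2).
- Comparison: the chosen plan sets against the shorter end game a much shorter front end, and a diradical collapse that is little affected by crowding.

**Alternative 3:** The cut is the ring B bond between the lactone α-carbon and the lactone quaternary carbon. Forward, ten-membered lactone A5 would be enolised and silylated (LiN(i-Pr)2, Me3SiCl) and rearrange on warming (Ireland–Claisen) across the ring A alkene to ring B carboxylic acid A6.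
- Merits: chirality is transferred suprafacially from the oxygen-bearing carbon to the quaternary carbon, the enolate geometry is fixed by the ring, and the reaction type is dependable. Stereocontrol at the lactone quaternary carbon is the most secure of all four plans.
- Weak points: the rearrangement consumes the C–O bond that the target needs, since the future acetate carbon ends as an alkene carbon in A6 and must be re-oxygenated. The carboxyl group of A6 sits on a saturated carbon, so the ring B alkene must still be introduced. Two ketals have to be carried, and a strained ten-membered lactone bridging rings A and C must be closed.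
- Comparison: the chosen plan keeps every late functional group in place or latent (allyl for the aldehyde, alkyne for the methylene). Against the better control at the quaternary carbon it sets an auxiliary-controlled Birch alkylation.

Key step: step 13

Assumption: the (R)-amine 2 directs allylation to the face that gives the (S) quaternary carbon of 7 (chelated potassium enolate, attack away from the methoxymethyl arm); if the sense were opposite, the (S)-amine would be used and nothing else changes.

Assumption: acid 1 is taken as a purchasable compound.

## Route

Step 1
Reactants: 1 5-hydroxy-2-methoxybenzoic acid; 2 (R)-2-(methoxymethyl)pyrrolidine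
Product: 3 (R)-(5-hydroxy-2-methoxyphenyl)[2-(methoxymethyl)pyrrolidin-1-yl]methanone
Conditions: DCC, HOBt (cat.), CH2Cl2, 0 → 23 °C
Reagents that add atoms: none
Why: Carbodiimide amide coupling; the secondary amine is far more nucleophilic than the phenol toward the activated acid. No stereocentre is formed; the auxiliary brings its own.

Step 2
Reactants: 3 (R)-(5-hydroxy-2-methoxyphenyl)[2-(methoxymethyl)pyrrolidin-1-yl]methanone
Product: 4 (R)-[2-methoxy-5-(triisopropylsilyloxy)phenyl][2-(methoxymethyl)pyrrolidin-1-yl]methanone
Conditions: TIPSCl, imidazole, DMF, 23 °C
Reagents that add atoms: chlorotriisopropylsilane, CC(C)[Si](Cl)(C(C)C)C(C)C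
Why: Imidazole-promoted silylation of a phenol. The bulky aryl silyl ether is chosen to survive dissolving-metal reduction and to emerge as a silyl enol ether.

Step 3
Reactants: 4 (R)-[2-methoxy-5-(triisopropylsilyloxy)phenyl][2-(methoxymethyl)pyrrolidin-1-yl]methanone; 5 allyl bromide
Product: 7 [(S)-1-allyl-2-methoxy-5-(triisopropylsilyloxy)cyclohexa-2,5-dien-1-yl][(R)-2-(methoxymethyl)pyrrolidin-1-yl]methanone, via potassium amide enolate 6 (not isolated)
Conditions: K (2.2 equiv), t-BuOH (1.0 equiv), NH3/THF, −78 °C; then 5, −78 °C; NH4Cl
Reagents that add atoms: none
Why: Birch reduction–alkylation of an ortho-methoxybenzamide: two electrons and one proton (at the carbon para to the carbonyl) give enolate 6, which allyl bromide alkylates at the former ipso carbon. The chelated enolate of the methoxymethylpyrrolidine amide exposes one face, which sets the quaternary carbon (S). Both oxygen substituents stay on sp2 carbons, the silyl one as a silyl enol ether whose double bond points to the quaternary carbon.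

Step 4
Reactants: 7 [(S)-1-allyl-2-methoxy-5-(triisopropylsilyloxy)cyclohexa-2,5-dien-1-yl][(R)-2-(methoxymethyl)pyrrolidin-1-yl]methanone
Product: 8 (S)-3-allyl-4-methoxy-3-{[(R)-2-(methoxymethyl)pyrrolidin-1-yl]carbonyl}cyclohexa-1,4-dien-1-yl trifluoromethanesulfonate
Conditions: CsF, PhNTf2, DME, 23 °C
Reagents that add atoms: N-phenylbis(trifluoromethanesulfonimide), O=S(=O)(N(c1ccccc1)S(=O)(=O)C(F)(F)F)C(F)(F)F
Why: Fluoride releases the enolate from the silyl enol ether with its double bond in place, and PhNTf2, present from the start, traps it on oxygen before proton transfer can move it (regiospecific enol triflate formation). The methyl enol ether and the amide are inert.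

Step 5
Reactants: 8 (S)-3-allyl-4-methoxy-3-{[(R)-2-(methoxymethyl)pyrrolidin-1-yl]carbonyl}cyclohexa-1,4-dien-1-yl trifluoromethanesulfonate; 9 3-bromofuran
Product: 12 [(S)-1-allyl-5-(3-bromofuran-2-yl)-2-methoxycyclohexa-2,5-dien-1-yl][(R)-2-(methoxymethyl)pyrrolidin-1-yl]methanone, via 3-bromo-2-lithiofuran 10 (not isolated), via (3-bromofuran-2-yl)zinc chloride 11 (not isolated)
Conditions: 9, LiN(i-Pr)2, THF, −78 °C; ZnCl2; then 8, Pd(PPh3)4 (5 mol%), THF, 23 → 45 °C
Reagents that add atoms: none
Why: Negishi coupling: 3-bromofuran is deprotonated at C2, between oxygen and bromine, transmetalated to zinc and coupled with the alkenyl triflate. Zerovalent palladium inserts into the triflate much faster than into the electron-rich C–Br bond, which is kept for step 11.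

Step 6
Reactants: 12 [(S)-1-allyl-5-(3-bromofuran-2-yl)-2-methoxycyclohexa-2,5-dien-1-yl][(R)-2-(methoxymethyl)pyrrolidin-1-yl]methanone
Product: 14 (R)-2-allyl-4-(3-bromofuran-2-yl)-2-(hydroxymethyl)cyclohex-3-en-1-one, via enol ether alcohol 13 (not isolated)
Conditions: LiH2NBH3 (from BH3·NH3 and LiN(i-Pr)2), THF, 0 → 23 °C; then 1 M HCl, THF, 0 °C
Reagents that add atoms: water, O
Why: Lithium amidotrihydroborate reduces tertiary amides, including those on quaternary carbons, to primary alcohols and releases the amine, so 2 is recovered. The acidic work-up hydrolyses the methyl enol ether of 13 to the ketone; its α-carbon is quaternary, so the ring alkene cannot move into conjugation.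

Step 7
Reactants: 14 (R)-2-allyl-4-(3-bromofuran-2-yl)-2-(hydroxymethyl)cyclohex-3-en-1-one
Product: 15 (R)-2-allyl-4-(3-bromofuran-2-yl)-2-[(tert-butyldiphenylsilyloxy)methyl]cyclohex-3-en-1-one
Conditions: TBDPSCl, imidazole, DMAP (cat.), CH2Cl2, 23 °C
Reagents that add atoms: tert-butylchlorodiphenylsilane, CC(C)(C)[Si](Cl)(c1ccccc1)c1ccccc1
Why: Silylation of a primary alcohol; the mild base does not provoke retro-aldol loss of the hydroxymethyl group. The bulky ether is the face-blocking group of step 13.

Step 8
Reactants: 15 (R)-2-allyl-4-(3-bromofuran-2-yl)-2-[(tert-butyldiphenylsilyloxy)methyl]cyclohex-3-en-1-one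
Product: 17 (R)-6-allyl-4-(3-bromofuran-2-yl)-6-[(tert-butyldiphenylsilyloxy)methyl]cyclohexa-1,4-dien-1-yl trifluoromethanesulfonate, via potassium enolate 16 (not isolated)
Conditions: KN(SiMe3)2 (1.05 equiv), THF, −78 °C; then PhNTf2, −78 → 0 °C
Reagents that add atoms: N-phenylbis(trifluoromethanesulfonimide), O=S(=O)(N(c1ccccc1)S(=O)(=O)C(F)(F)F)C(F)(F)F
Why: The ketone can enolise only toward its CH2 group, so enolate formation and O-triflation give one enol triflate. One equivalent of base at −78 °C leaves the doubly allylic CH2 alone.

Step 9
Reactants: 17 (R)-6-allyl-4-(3-bromofuran-2-yl)-6-[(tert-butyldiphenylsilyloxy)methyl]cyclohexa-1,4-dien-1-yl trifluoromethanesulfonate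
Product: 18 methyl (S)-6-allyl-4-(3-bromofuran-2-yl)-6-[(tert-butyldiphenylsilyloxy)methyl]cyclohexa-1,4-diene-1-carboxylate
Conditions: Pd(OAc)2 (5 mol%), dppf, CO (1 atm), MeOH, Et3N, DMF, 40 °C
Reagents that add atoms: carbon monoxide, [C-]#[O+]; methanol, CO
Why: Palladium-catalysed methoxycarbonylation of an alkenyl triflate (oxidative addition, CO insertion, methanolysis). At 40 °C the furyl bromide does not react.

Step 10
Reactants: 19 (E)-3-methylpent-2-en-4-yn-1-ol
Product: 20 (E)-3-methylpent-2-en-4-ynal
Conditions: MnO2, CH2Cl2, 23 °C; filtered and used as a solution
Reagents that add atoms: none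
Why: MnO2 oxidises the allylic alcohol to the enal and leaves the alkyne and the alkene geometry untouched.

Step 11
Reactants: 18 methyl (S)-6-allyl-4-(3-bromofuran-2-yl)-6-[(tert-butyldiphenylsilyloxy)methyl]cyclohexa-1,4-diene-1-carboxylate; 20 (E)-3-methylpent-2-en-4-ynal
Product: 23 methyl (6S)-6-allyl-6-[(tert-butyldiphenylsilyloxy)methyl]-4-{3-[(E)-1-hydroxy-3-methylpent-2-en-4-yn-1-yl]furan-2-yl}cyclohexa-1,4-diene-1-carboxylate (both carbinol epimers), via 3-furyllithium 21 (not isolated), via 3-furylmagnesium bromide 22 (not isolated)
Conditions: t-BuLi (2.0 equiv), THF/Et2O, −100 °C, 5 min; MgBr2·OEt2, −100 → −78 °C; then 20, −78 → −20 °C; NH4Cl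
Reagents that add atoms: none
Why: Bromine–lithium exchange at −100 °C is faster than addition to the hindered conjugated ester. Transmetalation to magnesium lowers the basicity, so the aryl Grignard reagent adds to the aldehyde carbonyl and not to the ester or the alkyne C–H. The new carbinol centre is removed in step 12.

Step 12
Reactants: 23 methyl (6S)-6-allyl-6-[(tert-butyldiphenylsilyloxy)methyl]-4-{3-[(E)-1-hydroxy-3-methylpent-2-en-4-yn-1-yl]furan-2-yl}cyclohexa-1,4-diene-1-carboxylate
Product: 24 methyl (S)-6-allyl-6-[(tert-butyldiphenylsilyloxy)methyl]-4-{3-[(E)-3-methylpent-2-en-4-ynoyl]furan-2-yl}cyclohexa-1,4-diene-1-carboxylate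
Conditions: MnO2, CH2Cl2, 23 °C
Reagents that add atoms: none
Why: MnO2 oxidises the doubly activated (furyl and allylic) alcohol under neutral conditions, which spares the base-sensitive skipped diene.

Step 13
Reactants: 24 methyl (S)-6-allyl-6-[(tert-butyldiphenylsilyloxy)methyl]-4-{3-[(E)-3-methylpent-2-en-4-ynoyl]furan-2-yl}cyclohexa-1,4-diene-1-carboxylate
Product: 25 cyclobutane photoadduct (ester and silyl ether of 24 kept; α-carbon bonded to the furyl-bearing ring B carbon, β-carbon to the neighbouring CH; cyclobutane cis-fused on the allyl face of ring B; ethynyl beside the quaternary carbon, methyl outside)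
Conditions: hν (366 nm), degassed CH2Cl2 (2 mM), −20 °C
Reagents that add atoms: none
Why: Intramolecular enone–alkene [2+2] photocycloaddition: light of 366 nm is absorbed by the conjugated 2-alkenyl-3-acylfuran enone, and after intersystem crossing the triplet enone attacks the ring B alkene held three atoms away by the furan. The α-carbon bonds first to the furyl-bearing alkene carbon, a 1,5-closure (rule of five) that makes the five-membered ring and leaves a triplet 1,4-diradical, secondary on the ring B CH and tertiary propargylic on the β-carbon; after spin inversion the two radical centres join in a 1,4-closure to the cyclobutane, which creates the bond between the methyl-bearing carbon and the future central CH without any demand on nucleophile or electrophile access. The closest known reaction type is the photocycloaddition of enones to alkenes tethered through three atoms, which gives bicyclo[3.2.0]heptanones in the same straight sense. Of the four new stereocentres, the furyl-bearing carbon and the neighbouring CH are cis by the cyclobutane itself, and the α-carbon follows from the cis fusion of the four- and five-membered rings. The face of ring B is chosen by the quaternary carbon of 24: the tert-butyldiphenylsilyloxymethyl arm, held pseudo-axial by the ester on the adjacent sp2 carbon, covers one face, so the enone adds on the face of the smaller allyl arm. At the β-carbon the rod-like ethynyl group takes the crowded position beside the quaternary carbon and the methyl group points away, which is the weaker control. The geometry of the enone double bond is lost in the triplet and does not matter, and a diradical that reverts only returns 24. The selectivities needed are therefore the face of ring B and the ethynyl-inside closure, and both rest on the single stereocentre of 24.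

Step 14
Reactants: 25 cyclobutane photoadduct
Product: 27 lactone photoadduct (butenolide closed between the hydroxymethyl arm and the ring B carboxyl; cyclobutane unchanged), via hydroxy ester 26 (not isolated)
Conditions: Bu4NF, AcOH (1:1), THF, 23 → 40 °C; then PPTS (cat.), toluene, 50 °C
Reagents that add atoms: none
Why: Buffered fluoride removes the silyl group without exposing the strained ketone or the γ-CH2 of the enoate to strong base. The freed alcohol is held cis to the ester on the cyclohexene and lactonises under mild acid. No stereocentre changes.

Step 15
Reactants: 27 lactone photoadduct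
Product: 28 ring-expanded keto lactone (furan-fused cycloheptanone, cis B/C fusion; allyl on the lactone quaternary carbon, ethynyl and methyl on the other quaternary carbon)
Conditions: SmI2 (2.5 equiv), THF/MeOH (10:1), −78 °C; NH4Cl
Reagents that add atoms: none
Why: Ketyl radical-anion fragmentation of a cyclobutyl ketone (two-carbon ring expansion): electron transfer to the acylfuran and cleavage of the ring-fusion bond, which links the ketone α-carbon to the furyl-bearing carbon, releases the strain of the fused four- and five-membered rings and leaves a tertiary, furan-stabilised radical. A second electron and MeOH deliver hydrogen to that carbon from the convex face, opposite the pseudo-axial allyl arm and the ethynyl-bearing carbon, which gives the cis B/C fusion (R). The butenolide is reduced far more slowly than the aryl ketone at −78 °C without polar additives.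

Step 16
Reactants: 28 ring-expanded keto lactone
Product: 29 aldehyde (CH2CHO arm on the lactone quaternary carbon)
Conditions: OsO4 (2 mol%), NaIO4, 2,6-lutidine, dioxane/H2O (3:1), 23 °C
Reagents that add atoms: sodium periodate, [Na+].[O-]I(=O)(=O)=O (terminal oxidant; the aldehyde oxygen passes through catalytic osmium tetroxide, O=[Os](=O)(=O)=O)
Why: Lemieux–Johnson cleavage: OsO4 dihydroxylates the monosubstituted alkene much faster than the conjugated lactone alkene, the alkyne or the acyl-deactivated furan, and periodate cleaves the diol. Ozone is avoided because of the furan.

Step 17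
Reactants: 29 aldehyde
Product: 31 allylic alcohol (ring A closed; exocyclic methylene; hydroxyl equatorial, S), via triethylsilyl ether 30 (not isolated)
Conditions: Ni(cod)2 (15 mol%), PBu3 (30 mol%), Et3SiH (5 equiv), THF, 45 °C; then Bu4NF, AcOH, THF, 0 °C
Reagents that add atoms: triethylsilane, CC[SiH](CC)CC (silicon stays only in 30; 31 keeps hydrogen from it)
Why: Nickel-catalysed reductive alkyne–aldehyde cyclisation: zerovalent nickel joins the aldehyde carbon to the internal alkyne carbon through an oxanickelacyclopentene, and the silane cleaves the Ni–O bond and puts hydrogen on the terminal carbon, giving the six-membered ring with exocyclic methylene and silyl ether. The lactone locks ring B so that ring A closes as a chair whose upper axial positions carry the lactone CH2 and the methyl group; the C–O bond, held near the plane of the alkyne in the metallacycle, takes the equatorial position, which is the (S) carbinol. Buffered fluoride then frees the alcohol.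

Step 18
Reactants: 31 allylic alcohol
Product: 32 target CNP0273675.2
Conditions: Ac2O, DMAP (cat.), pyridine, CH2Cl2, 0 → 23 °C
Reagents that add atoms: acetic anhydride, CC(=O)OC(C)=O
Why: DMAP-catalysed acetylation of a secondary allylic alcohol with retention. The mild base leaves the furfuryl CH and the lactone untouched.

## Compound list

1 | 5-hydroxy-2-methoxybenzoic acid | COc1ccc(O)cc1C(=O)O | starting material
2 | (R)-2-(methoxymethyl)pyrrolidine | COC[C@H]1CCCN1 | starting material
3 | (R)-(5-hydroxy-2-methoxyphenyl)[2-(methoxymethyl)pyrrolidin-1-yl]methanone | COC[C@H]1CCCN1C(=O)c1cc(O)ccc1OC | intermediate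
4 | (R)-[2-methoxy-5-(triisopropylsilyloxy)phenyl][2-(methoxymethyl)pyrrolidin-1-yl]methanone | COC[C@H]1CCCN1C(=O)c1cc(O[Si](C(C)C)(C(C)C)C(C)C)ccc1OC | intermediate
5 | allyl bromide | C=CCBr | starting material
6 | potassium amide enolate from Birch reduction of 4 (1,4-dihydro ring, exocyclic enolate) | COC[C@H]1CCCN1C([O-])=C1C=C(O[Si](C(C)C)(C(C)C)C(C)C)CC=C1OC.[K+] | intermediate (not isolated)
7 | [(S)-1-allyl-2-methoxy-5-(triisopropylsilyloxy)cyclohexa-2,5-dien-1-yl][(R)-2-(methoxymethyl)pyrrolidin-1-yl]methanone | C=CC[C@@]1(C(=O)N2CCC[C@@H]2COC)C(OC)=CCC(O[Si](C(C)C)(C(C)C)C(C)C)=C1 | intermediate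
8 | (S)-3-allyl-4-methoxy-3-{[(R)-2-(methoxymethyl)pyrrolidin-1-yl]carbonyl}cyclohexa-1,4-dien-1-yl trifluoromethanesulfonate | C=CC[C@@]1(C(=O)N2CCC[C@@H]2COC)C(OC)=CCC(OS(=O)(=O)C(F)(F)F)=C1 | intermediate
9 | 3-bromofuran | Brc1ccoc1 | starting material
10 | 3-bromo-2-lithiofuran | [Li]c1occc1Br | intermediate (not isolated)
11 | (3-bromofuran-2-yl)zinc chloride | Cl[Zn]c1occc1Br | intermediate (not isolated)
12 | [(S)-1-allyl-5-(3-bromofuran-2-yl)-2-methoxycyclohexa-2,5-dien-1-yl][(R)-2-(methoxymethyl)pyrrolidin-1-yl]methanone | C=CC[C@@]1(C(=O)N2CCC[C@@H]2COC)C(OC)=CCC(c2occc2Br)=C1 | intermediate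
13 | [(R)-1-allyl-5-(3-bromofuran-2-yl)-2-methoxycyclohexa-2,5-dien-1-yl]methanol | C=CC[C@@]1(CO)C(OC)=CCC(c2occc2Br)=C1 | intermediate (not isolated)
14 | (R)-2-allyl-4-(3-bromofuran-2-yl)-2-(hydroxymethyl)cyclohex-3-en-1-one | C=CC[C@@]1(CO)C(=O)CCC(c2occc2Br)=C1 | intermediate
15 | (R)-2-allyl-4-(3-bromofuran-2-yl)-2-[(tert-butyldiphenylsilyloxy)methyl]cyclohex-3-en-1-one | C=CC[C@@]1(CO[Si](c2ccccc2)(c2ccccc2)C(C)(C)C)C(=O)CCC(c2occc2Br)=C1 | intermediate
16 | potassium enolate of 15 | C=CC[C@@]1(CO[Si](c2ccccc2)(c2ccccc2)C(C)(C)C)C([O-])=CCC(c2occc2Br)=C1.[K+] | intermediate (not isolated)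
17 | (R)-6-allyl-4-(3-bromofuran-2-yl)-6-[(tert-butyldiphenylsilyloxy)methyl]cyclohexa-1,4-dien-1-yl trifluoromethanesulfonate | C=CC[C@@]1(CO[Si](c2ccccc2)(c2ccccc2)C(C)(C)C)C(OS(=O)(=O)C(F)(F)F)=CCC(c2occc2Br)=C1 | intermediate
18 | methyl (S)-6-allyl-4-(3-bromofuran-2-yl)-6-[(tert-butyldiphenylsilyloxy)methyl]cyclohexa-1,4-diene-1-carboxylate | C=CC[C@@]1(CO[Si](c2ccccc2)(c2ccccc2)C(C)(C)C)C(C(=O)OC)=CCC(c2occc2Br)=C1 | intermediate
19 | (E)-3-methylpent-2-en-4-yn-1-ol | C#C/C(C)=C/CO | starting material
20 | (E)-3-methylpent-2-en-4-ynal | C#C/C(C)=C/C=O | intermediate
21 | 3-furyllithium formed from 18 | C=CC[C@@]1(CO[Si](c2ccccc2)(c2ccccc2)C(C)(C)C)C(C(=O)OC)=CCC(c2occc2[Li])=C1 | intermediate (not isolated)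
22 | 3-furylmagnesium bromide formed from 21 | C=CC[C@@]1(CO[Si](c2ccccc2)(c2ccccc2)C(C)(C)C)C(C(=O)OC)=CCC(c2occc2[Mg]Br)=C1 | intermediate (not isolated)
23 | methyl (6S)-6-allyl-6-[(tert-butyldiphenylsilyloxy)methyl]-4-{3-[(E)-1-hydroxy-3-methylpent-2-en-4-yn-1-yl]furan-2-yl}cyclohexa-1,4-diene-1-carboxylate, both carbinol epimers | C=CC[C@@]1(CO[Si](c2ccccc2)(c2ccccc2)C(C)(C)C)C(C(=O)OC)=CCC(c2occc2C(O)/C=C(/C#C)C)=C1 | intermediate
24 | methyl (S)-6-allyl-6-[(tert-butyldiphenylsilyloxy)methyl]-4-{3-[(E)-3-methylpent-2-en-4-ynoyl]furan-2-yl}cyclohexa-1,4-diene-1-carboxylate | C=CC[C@@]1(CO[Si](c2ccccc2)(c2ccccc2)C(C)(C)C)C(C(=O)OC)=CCC(c2occc2C(=O)/C=C(/C#C)C)=C1 | intermediate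
25 | cyclobutane photoadduct: furan-fused cyclopentanone cis-fused to a cyclobutane that is cis-fused to ring B on the allyl face; ethynyl beside the lactone-to-be quaternary carbon, methyl outside; methyl ester and silyl ether kept | C=CC[C@@]1(CO[Si](c2ccccc2)(c2ccccc2)C(C)(C)C)C(C(=O)OC)=CC[C@@]23c4occc4C(=O)[C@@H]2[C@@](C)(C#C)[C@@H]13 | intermediate
26 | hydroxy ester from desilylation of 25 | C=CC[C@@]1(CO)C(C(=O)OC)=CC[C@@]23c4occc4C(=O)[C@@H]2[C@@](C)(C#C)[C@@H]13 | intermediate (not isolated)
27 | lactone photoadduct: 25 with the butenolide closed | C=CC[C@@]12COC(=O)C1=CC[C@@]34c5occc5C(=O)[C@@H]3[C@@](C)(C#C)[C@@H]24 | intermediate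
28 | ring-expanded keto lactone: ring B with butenolide, furan-fused cycloheptanone, cis B/C fusion; allyl on the (S) lactone quaternary carbon; ethynyl and methyl on the (R) quaternary carbon; furyl CH (R); central CH (S) | C=CC[C@@]12COC(=O)C1=CC[C@H]1c3occc3C(=O)C[C@@](C)(C#C)[C@H]12 | intermediate
29 | aldehyde: 28 with the allyl group cut down to CH2CHO | O=CC[C@@]12COC(=O)C1=CC[C@H]1c3occc3C(=O)C[C@@](C)(C#C)[C@H]12 | intermediate
30 | triethylsilyl ether of 31 | C=C1[C@@H](O[Si](CC)(CC)CC)C[C@@]23COC(=O)C2=CC[C@H]2c4occc4C(=O)C[C@]1(C)[C@H]23 | intermediate (not isolated)
31 | deacetyl target: tetracycle with exocyclic methylene and (S) allylic alcohol | C=C1[C@@H](O)C[C@@]23COC(=O)C2=CC[C@H]2c4occc4C(=O)C[C@]1(C)[C@H]23 | intermediate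
32 | CNP0273675.2 | C=C1[C@@H](OC(C)=O)C[C@@]23COC(=O)C2=CC[C@H]2c4occc4C(=O)C[C@]1(C)[C@H]23 | target

## Step count and risks

Total steps: 18. Longest linear sequence: 17 (steps 1–9 and 11–18; step 10 is a one-step side branch).

**Step 13 (key step).** The most likely failure is weak discrimination between the two faces of ring B, since both arms on the quaternary carbon begin with a CH2 group. Closure of the diradical with the ethynyl group outside is a second risk. Reversion of the diradical only lowers the rate.

Fallback (locks the face by tying the two-carbon arm back): it sets out from 24 and returns at 29.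
- OsO4/NaIO4 cleaves the allyl group of 24 to aldehyde F1.
- NaBH(OAc)3 reduces only the aldehyde, to primary alcohol F2.
- Camphorsulfonic acid closes F2 onto the ring B ester as δ-lactone F3. Here the two-carbon arm is pulled into the plane of ring B and the silyloxymethyl arm is forced pseudo-axial.
- Irradiation as in step 13 gives photoadduct F4.
- Bu4NF frees the primary alkoxide, which takes over the acyl group and gives the five-membered lactone with a free hydroxyethyl arm, hydroxy lactone F5.
- SmI2/MeOH as in step 15 gives ring-expanded alcohol F6.
- Dess–Martin oxidation of F6 gives 29.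

**Step 15.** The ring-fusion bond lies close to the plane of the five-membered ring and overlaps poorly with the ketyl π system. Cleavage of the other cyclobutane bond at the α-carbon, which would give a tertiary propargylic radical, may therefore compete. Protonation on the wrong face and reduction of the butenolide are lesser risks.

Fallback (polar cleavage from the ring B side, where only the ring-fusion bond can break): it sets out from 27 and returns at 28.
- KOt-Bu in THF at −40 °C removes a γ-proton of the butenolide at the CH2 next to the furyl-bearing carbon. The dienolate expels the ketone enolate (vinylogous retro-Michael opening of the cyclobutane) and gives ring-expanded diene F7.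
- SmI2/MeOH then reduces the extended, doubly activated diene with protonation at the furyl carbon from the convex face. DBU returns any deconjugated lactone to conjugation, giving 28.

**Step 11.** The organolithium may add to the methyl ester or deprotonate the doubly allylic CH2 (moving the skipped diene into conjugation) or the alkyne before it reaches the aldehyde.

Fallback (carries the carboxyl group as its salt, which organolithiums do not attack at low temperature): it sets out from 17 and returns at 23.
- Hydroxycarbonylation of 17 (Pd(OAc)2, dppf, CO, KOAc, DMSO/H2O) gives carboxylic acid F8.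
- NaH forms the sodium carboxylate; t-BuLi, MgBr2·OEt2 and 20 as in step 11 give hydroxy acid F9.
- Me3SiCHN2 in MeOH/toluene esterifies F9 to 23.

**Step 17.** The carbinol may form with the oxygen axial if the metallacycle closes through a twisted ring A. Simple hydrosilylation of the aldehyde would lower the yield.

Fallback (accepts the epimer and inverts it while the acetate is introduced): it sets out from 29 and returns at 32. The cyclisation of step 17 then gives epimeric alcohol F10, and a Mitsunobu reaction (PPh3, DIAD, AcOH) displaces the axial oxygen from the open equatorial side to give 32 directly.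

## Further compounds

F1 | step 13 | aldehyde from cleavage of the allyl group of 24 | O=CC[C@@]1(CO[Si](c2ccccc2)(c2ccccc2)C(C)(C)C)C(C(=O)OC)=CCC(c2occc2C(=O)/C=C(/C#C)C)=C1
F2 | step 13 | primary alcohol from reduction of F1 | OCC[C@@]1(CO[Si](c2ccccc2)(c2ccccc2)C(C)(C)C)C(C(=O)OC)=CCC(c2occc2C(=O)/C=C(/C#C)C)=C1
F3 | step 13 | δ-lactone with the two-carbon arm closed onto the ring B carboxyl; silyl ether and enynone arm kept | O=C1OCC[C@@]2(CO[Si](c3ccccc3)(c3ccccc3)C(C)(C)C)C1=CCC(c1occc1C(=O)/C=C(/C#C)C)=C2
F4 | step 13 | cyclobutane photoadduct of F3 | O=C1OCC[C@@]2(CO[Si](c3ccccc3)(c3ccccc3)C(C)(C)C)C1=CC[C@@]13c4occc4C(=O)[C@@H]1[C@@](C)(C#C)[C@@H]23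
F5 | step 13 | butenolide photoadduct with free 2-hydroxyethyl arm | OCC[C@@]12COC(=O)C1=CC[C@@]34c5occc5C(=O)[C@@H]3[C@@](C)(C#C)[C@@H]24
F6 | step 13 | ring-expanded keto lactone with 2-hydroxyethyl arm | OCC[C@@]12COC(=O)C1=CC[C@H]1c3occc3C(=O)C[C@@](C)(C#C)[C@H]12
F7 | step 15 | ring-expanded diene lactone (furyl-bearing carbon sp2, double bond to the former ring B CH2) | C=CC[C@@]12COC(=O)C1=CC=C1c3occc3C(=O)C[C@@](C)(C#C)[C@H]12
F8 | step 11 | carboxylic acid corresponding to ester 18 | C=CC[C@@]1(CO[Si](c2ccccc2)(c2ccccc2)C(C)(C)C)C(C(=O)O)=CCC(c2occc2Br)=C1
F9 | step 11 | hydroxy acid corresponding to 23 | C=CC[C@@]1(CO[Si](c2ccccc2)(c2ccccc2)C(C)(C)C)C(C(=O)O)=CCC(c2occc2C(O)/C=C(/C#C)C)=C1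
F10 | step 17 | carbinol epimer of 31 (hydroxyl axial) | C=C1[C@H](O)C[C@@]23COC(=O)C2=CC[C@H]2c4occc4C(=O)C[C@]1(C)[C@H]23
A1 | alternative 1 | bridged vinyl carbinol (bicyclo[2.2.2]octene, substrate of the oxy-Cope rearrangement) | C=C[C@]1(O)[C@H]2C[C@H]3c4occc4C4(OCCO4)C[C@]1(C)[C@H]3C1=C2C(=O)OC1
A2 | alternative 1 | ring A ketone with the complete carbon skeleton | O=C1CC[C@@]23COC(=O)C2=CC[C@H]2c4occc4C4(OCCO4)C[C@]1(C)[C@H]23
A3 | alternative 2 | nine-membered cyclic allyl vinyl ether | C=C1OCC2=C(C)[C@@H]3[C@@H](CC=C(CO[Si](C)(C)C(C)(C)C)[C@]3(CO[Si](C)(C)C(C)(C)C)C[C@@H]2OCc2ccc(OC)cc2)c2occc12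
A4 | alternative 2 | tetracyclic ketone with the lactone carried as a diol bis-silyl ether | C=C1[C@@H](OCc2ccc(OC)cc2)C[C@@]2(CO[Si](C)(C)C(C)(C)C)C(CO[Si](C)(C)C(C)(C)C)=CC[C@H]3c4occc4C(=O)C[C@]1(C)[C@@H]23
A5 | alternative 3 | ten-membered lactone bridging rings A and C | O=C1CCC[C@H]2c3occc3C3(OCCO3)C[C@@]3(C)C(OC)(OC)[C@@H](O1)C=C(CO[Si](C)(C)C(C)(C)C)[C@@H]23
A6 | alternative 3 | ring B carboxylic acid | OC(=O)[C@H]1CC[C@H]2c3occc3C3(OCCO3)C[C@@]3(C)C(OC)(OC)C=C[C@]1(CO[Si](C)(C)C(C)(C)C)[C@@H]23
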